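**Plan**

1. Retrosynthesis: the ketone is traced back to a silyl-protected carbinol, and the hydrogen on ring carbon C2 to a methyl ester that acts as a traceless activator and leaves as CO2. The benzene ring is then cut at C1–C6 and C2–C3 into a 5-silyloxyicos-2-ynoate and the bis(trimethylsilyl) dienol ether of methyl acetoacetate.
2. Enabling feature: with C1 as the ring carbon carrying the 2-oxoheptadecyl chain, C3, C4, C5 and C6 carry O, H, O, H in turn, which is the oxidation pattern of the four-carbon chain of acetoacetate; C1 and C2 are two adjacent ring carbons that an alkyne can supply.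
3. The ynoate is cut at the alkyne–carboxyl bond and at the bond between the carbinol carbon and the propargylic CH2, leading to methyl chloroformate, propargyl bromide and hexadecanal.
4. Forward: the chain is assembled first (propargylation, silylation, carboxylation), the only ring arises in one Diels–Alder/aromatisation event, then the ester is removed and the carbinol is unveiled and oxidised behind benzyl-protected phenols.
5. Stereochemistry: the target has no stereocentre; the carbinol carbon is carried as a racemate and vanishes on oxidation.

Key step: step 6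

Remark: all intermediates with a silyloxy- or hydroxy-bearing chain carbon are racemic, and the geometry of the enol ether double bonds in the diene and its precursor is of no consequence because those carbons end up aromatic.

**Route**

Step 1
Reactants: 1 hexadecanal; 2 propargyl bromide
Product: 4 rac-nonadec-1-yn-4-ol, via propa-1,2-dienylzinc bromide 3 (not isolated)
Conditions: Zn dust, THF, 0 °C → rt; aq. work-up
Reagents that add atoms: none
Why: Zinc inserts into propargyl bromide to give the allenylzinc species, which adds to the aldehyde through a cyclic SE2' transition state (Barbier propargylation) to give the homopropargylic alcohol, whose new carbinol centre forms as a racemate and needs no control because it is later oxidised.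

Step 2
Reactants: 4 rac-nonadec-1-yn-4-ol
Product: 5 rac-triisopropyl(nonadec-1-yn-4-yloxy)silane
Conditions: iPr3SiOTf, 2,6-lutidine, CH2Cl2, 0 °C → rt
Reagents that add atoms: triisopropylsilyl trifluoromethanesulfonate, CC(C)[Si](OS(=O)(=O)C(F)(F)F)(C(C)C)C(C)C
Why: Silylation of a secondary alcohol with a silyl triflate and a hindered pyridine base is routine, and the bulky triisopropylsilyl ether is chosen because it must later survive hot alkali and a short acidic stage.

Step 3
Reactants: 5 rac-triisopropyl(nonadec-1-yn-4-yloxy)silane; 6 methyl chloroformate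
Product: 8 rac-methyl 5-(triisopropylsilyloxy)icos-2-ynoate, via lithium acetylide 7 (not isolated)
Conditions: n-BuLi, THF, −78 °C; ClCO2Me, −78 → 0 °C
Reagents that add atoms: none
Why: Deprotonation of the terminal alkyne and C-acylation of the lithium acetylide with a chloroformate is the standard ynoate synthesis, and low temperature without excess base should keep the CH2 next to the alkyne from isomerising to an allenoate or eliminating the silyloxy group.

Step 4
Reactants: 9 methyl acetoacetate
Product: 10 methyl 3-(trimethylsilyloxy)but-2-enoate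
Conditions: Me3SiCl, Et3N, hexane, rt
Reagents that add atoms: chlorotrimethylsilane, C[Si](C)(C)Cl
Why: O-silylation of the enol form of a β-ketoester with a chlorosilane and a tertiary amine gives the silyl enol ether, a routine enol silylation.

Step 5
Reactants: 10 methyl 3-(trimethylsilyloxy)but-2-enoate
Product: 12 1-methoxy-1,3-bis(trimethylsilyloxy)buta-1,3-diene, via lithium dienolate 11 (not isolated)
Conditions: LiN(i-Pr)2, THF, −78 °C; Me3SiCl, −78 °C → rt
Reagents that add atoms: chlorotrimethylsilane, C[Si](C)(C)Cl
Why: The amide base removes a γ-proton of the vinylogous ester and the resulting dienolate is trapped on oxygen by the chlorosilane, the standard kinetic enolate O-silylation that gives 1,1,3-trioxygenated dienes.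

Step 6
Reactants: 8 rac-methyl 5-(triisopropylsilyloxy)icos-2-ynoate; 12 1-methoxy-1,3-bis(trimethylsilyloxy)buta-1,3-diene
Product: 15 rac-methyl 2,4-dihydroxy-6-[2-(triisopropylsilyloxy)heptadecyl]benzoate, via cyclohexa-1,4-diene cycloadduct 13 (not isolated), via aryl bis(trimethylsilyl) ether 14 (not isolated)
Conditions: 12 (4 equiv, in portions), toluene, 130 °C (sealed tube); then 0.5 M HCl, THF, rt
Reagents that add atoms: none
Why: The electron-rich diene 12 and the electron-poor ynoate 8 should combine in a normal-electron-demand, strongly asynchronous [4+2] cycloaddition in which the unsubstituted CH2 terminus of 12, its most nucleophilic carbon, bonds to the chain-bearing β-carbon of 8 (ring bond C1–C6) and the ketene acetal carbon bonds to the ester-bearing α-carbon (ring bond C2–C3). The six-membered carbocycle is thus closed by an intermolecular Diels–Alder cycloaddition that makes both ring bonds in one event, after which cycloadduct 13 aromatises irreversibly by 1,4-elimination of methanol from the acetal carbon to give 14, whose two aryl trimethylsilyl ethers are hydrolysed by the mild acidic work-up while the triisopropylsilyl ether stays. The closest known reaction type is the thermal Diels–Alder benzannulation of 1,1,3-trioxygenated buta-1,3-dienes with alk-2-ynoates to 6-alkyl-2,4-dihydroxybenzoates. No lasting stereocentre is created, since the acetal carbon of 13 becomes aromatic and the silyloxy-bearing chain carbon is a racemic spectator. The step needs a single regiochemistry, chain ortho to the ester and meta to both oxygens, and the matched polarisation of the partners (acceptor ester on the alkyne α-carbon, donor oxygens on C1 and C3 of the diene) secures it. Because a β-alkylated ynoate is a sluggish dienophile, excess diene added in portions and prolonged heating are planned, and the silyl ether keeps the propargylic CH2 from isomerising and the carbinol from lactonising onto the ester.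

Step 7
Reactants: 15 rac-methyl 2,4-dihydroxy-6-[2-(triisopropylsilyloxy)heptadecyl]benzoate
Product: 17 rac-5-[2-(triisopropylsilyloxy)heptadecyl]benzene-1,3-diol, via resorcylic acid 16 (not isolated)
Conditions: KOH, EtOH–H2O, reflux; 1 M HCl to pH 3, 0 °C; then toluene, 100 °C
Reagents that add atoms: none
Why: Hot aqueous-alcoholic KOH saponifies the hindered salicylate-type ester and the freed 2,4-dihydroxybenzoic acid undergoes protodecarboxylation on gentle heating by ipso-protonation of its electron-rich ring, as β-resorcylic acids do, while the triisopropylsilyl ether should resist both stages and so prevent lactonisation.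

Step 8
Reactants: 17 rac-5-[2-(triisopropylsilyloxy)heptadecyl]benzene-1,3-diol
Product: 18 rac-1,3-bis(benzyloxy)-5-[2-(triisopropylsilyloxy)heptadecyl]benzene
Conditions: BnBr, K2CO3, DMF, rt
Reagents that add atoms: benzyl bromide, BrCc1ccccc1
Why: In this Williamson etherification K2CO3 deprotonates only the phenols, so both are benzylated while the silyl ether is untouched, and benzyl ethers tolerate fluoride and the oxidant and come off at the end under neutral conditions.

Step 9
Reactants: 18 rac-1,3-bis(benzyloxy)-5-[2-(triisopropylsilyloxy)heptadecyl]benzene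
Product: 19 rac-1-[3,5-bis(benzyloxy)phenyl]heptadecan-2-ol
Conditions: Bu4NF, THF, rt → 40 °C
Reagents that add atoms: none
Why: Fluoride-induced desilylation, driven by the strong Si–F bond, frees the secondary alcohol while the benzyl ethers are inert.

Step 10
Reactants: 19 rac-1-[3,5-bis(benzyloxy)phenyl]heptadecan-2-ol
Product: 20 1-[3,5-bis(benzyloxy)phenyl]heptadecan-2-one
Conditions: Dess–Martin periodinane, CH2Cl2, 0 °C → rt
Reagents that add atoms: none
Why: Dess–Martin oxidation converts the secondary alcohol into the ketone under mild, non-aqueous conditions that should limit enolisation and over-oxidation at the benzylic CH2, and it removes the only stereocentre of the route.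

Step 11
Reactants: 20 1-[3,5-bis(benzyloxy)phenyl]heptadecan-2-one
Product: 21 1-(3,5-dihydroxyphenyl)heptadecan-2-one
Conditions: H2 (1 atm), 10% Pd/C, EtOAc, rt
Reagents that add atoms: none
Why: Catalytic hydrogenolysis of aryl benzyl ethers over Pd/C is fast at atmospheric pressure, whereas the aliphatic ketone, which has no benzylic C–O bond, should not be reduced.

**Compound list**

1 | hexadecanal | CCCCCCCCCCCCCCCC=O | starting material
2 | propargyl bromide (3-bromoprop-1-yne) | C#CCBr | starting material
3 | propa-1,2-dienylzinc bromide | C=C=C[Zn]Br | intermediate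
4 | rac-nonadec-1-yn-4-ol | CCCCCCCCCCCCCCCC(O)CC#C | intermediate
5 | rac-triisopropyl(nonadec-1-yn-4-yloxy)silane | CCCCCCCCCCCCCCCC(O[Si](C(C)C)(C(C)C)C(C)C)CC#C | intermediate
6 | methyl chloroformate | COC(=O)Cl | starting material
7 | lithium acetylide of 5, rac-[4-(triisopropylsilyloxy)nonadec-1-yn-1-yl]lithium | [Li]C#CCC(O[Si](C(C)C)(C(C)C)C(C)C)CCCCCCCCCCCCCCC | intermediate
8 | rac-methyl 5-(triisopropylsilyloxy)icos-2-ynoate | CCCCCCCCCCCCCCCC(O[Si](C(C)C)(C(C)C)C(C)C)CC#CC(=O)OC | intermediate
9 | methyl acetoacetate | CC(=O)CC(=O)OC | starting material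
10 | methyl 3-(trimethylsilyloxy)but-2-enoate (E/Z mixture) | COC(=O)C=C(C)O[Si](C)(C)C | intermediate
11 | lithium 1-methoxy-3-(trimethylsilyloxy)buta-1,3-dien-1-olate | [Li]OC(OC)=CC(=C)O[Si](C)(C)C | intermediate
12 | 1-methoxy-1,3-bis(trimethylsilyloxy)buta-1,3-diene | COC(O[Si](C)(C)C)=CC(=C)O[Si](C)(C)C | intermediate
13 | methyl 6-methoxy-2-[2-(triisopropylsilyloxy)heptadecyl]-4,6-bis(trimethylsilyloxy)cyclohexa-1,4-diene-1-carboxylate (mixture of diastereomers) | COC(=O)C1=C(CC(O[Si](C(C)C)(C(C)C)C(C)C)CCCCCCCCCCCCCCC)CC(O[Si](C)(C)C)=CC1(OC)O[Si](C)(C)C | intermediate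
14 | rac-methyl 2-[2-(triisopropylsilyloxy)heptadecyl]-4,6-bis(trimethylsilyloxy)benzoate | CCCCCCCCCCCCCCCC(O[Si](C(C)C)(C(C)C)C(C)C)Cc1cc(O[Si](C)(C)C)cc(O[Si](C)(C)C)c1C(=O)OC | intermediate
15 | rac-methyl 2,4-dihydroxy-6-[2-(triisopropylsilyloxy)heptadecyl]benzoate | CCCCCCCCCCCCCCCC(O[Si](C(C)C)(C(C)C)C(C)C)Cc1cc(O)cc(O)c1C(=O)OC | intermediate
16 | rac-2,4-dihydroxy-6-[2-(triisopropylsilyloxy)heptadecyl]benzoic acid | CCCCCCCCCCCCCCCC(O[Si](C(C)C)(C(C)C)C(C)C)Cc1cc(O)cc(O)c1C(=O)O | intermediate
17 | rac-5-[2-(triisopropylsilyloxy)heptadecyl]benzene-1,3-diol | CCCCCCCCCCCCCCCC(O[Si](C(C)C)(C(C)C)C(C)C)Cc1cc(O)cc(O)c1 | intermediate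
18 | rac-1,3-bis(benzyloxy)-5-[2-(triisopropylsilyloxy)heptadecyl]benzene | CCCCCCCCCCCCCCCC(O[Si](C(C)C)(C(C)C)C(C)C)Cc1cc(OCc2ccccc2)cc(OCc2ccccc2)c1 | intermediate
19 | rac-1-[3,5-bis(benzyloxy)phenyl]heptadecan-2-ol | CCCCCCCCCCCCCCCC(O)Cc1cc(OCc2ccccc2)cc(OCc2ccccc2)c1 | intermediate
20 | 1-[3,5-bis(benzyloxy)phenyl]heptadecan-2-one | CCCCCCCCCCCCCCCC(=O)Cc1cc(OCc2ccccc2)cc(OCc2ccccc2)c1 | intermediate
21 | 1-(3,5-dihydroxyphenyl)heptadecan-2-one | CCCCCCCCCCCCCCCC(=O)Cc1cc(O)cc(O)c1 | target

**Step count**

Total: 11 steps. Longest linear sequence: 9 steps (steps 1, 2, 3, 6, 7, 8, 9, 10, 11, from hexadecanal); the diene branch (steps 4 and 5) joins at step 6.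

**Steps most likely to fail**

Step 6. The cycloaddition may stall: the β-alkylated ynoate reacts slowly, and at the temperature required the diene can be consumed by silyl migration, oligomerisation or hydrolysis by traces of moisture before the ring forms. The fallback sets out from hexadecanal 1 and returns at carbinol 19; it gives up the benzannulation and joins a preformed, protected resorcinol ring to the chain. Commercially available 3,5-bis(benzyloxy)benzyl bromide would be converted with Mg turnings in Et2O at 0 °C, by slow addition at high dilution to hold back Wurtz coupling, into [3,5-bis(benzyloxy)benzyl]magnesium bromide F1. Grignard addition of this reagent to 1 should give 19 directly, after which steps 10 and 11 follow unchanged.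

Step 7. Hydrolysis may stop short because the phenoxide dianion of the hindered salicylate repels hydroxide. Harsher treatment, or the acidic stage, may strip the silyl ether, after which the freed carbinol would lactonise onto the carboxyl group. The fallback sets out from alkyne 5 and returns at acid 16; it carries the activating group as an allyl ester that is removed without hydroxide. Lithium acetylide 7, generated from 5 as in step 3, would be acylated with allyl chloroformate to rac-allyl 5-(triisopropylsilyloxy)icos-2-ynoate F2. Cycloaddition with diene 12 under the conditions of step 6 would pass through allyl 6-methoxy-2-[2-(triisopropylsilyloxy)heptadecyl]-4,6-bis(trimethylsilyloxy)cyclohexa-1,4-diene-1-carboxylate F3 and rac-allyl 2-[2-(triisopropylsilyloxy)heptadecyl]-4,6-bis(trimethylsilyloxy)benzoate F4 to rac-allyl 2,4-dihydroxy-6-[2-(triisopropylsilyloxy)heptadecyl]benzoate F5. Allyl transfer to morpholine catalysed by Pd(PPh3)4 (THF, rt) would then release acid 16 under neutral conditions, and 16 is decarboxylated in warm toluene to 17 as in the second half of step 7.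

Step 8. The ambident resorcinol dianion may be alkylated on carbon as well as on oxygen, or the second O-alkylation may lag, giving mixtures that are hard to separate. The fallback sets out from resorcinol 17 and returns at target 21; it protects the phenols as acetates, which form on oxygen only. Ac2O in pyridine should give rac-5-[2-(triisopropylsilyloxy)heptadecyl]-1,3-phenylene diacetate F6. Aqueous HF in MeCN, an acidic fluoride source that should leave aryl acetates intact, would free the carbinol to give rac-5-(2-hydroxyheptadecyl)-1,3-phenylene diacetate F7. Dess–Martin oxidation would give 5-(2-oxoheptadecyl)-1,3-phenylene diacetate F8, and K2CO3 in MeOH at 0 °C would remove both acetates to give 21.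

**Further compounds**

F1 | step 6 | [3,5-bis(benzyloxy)benzyl]magnesium bromide | Br[Mg]Cc1cc(OCc2ccccc2)cc(OCc2ccccc2)c1
F2 | step 7 | rac-allyl 5-(triisopropylsilyloxy)icos-2-ynoate | CCCCCCCCCCCCCCCC(O[Si](C(C)C)(C(C)C)C(C)C)CC#CC(=O)OCC=C
F3 | step 7 | allyl 6-methoxy-2-[2-(triisopropylsilyloxy)heptadecyl]-4,6-bis(trimethylsilyloxy)cyclohexa-1,4-diene-1-carboxylate | C=CCOC(=O)C1=C(CC(O[Si](C(C)C)(C(C)C)C(C)C)CCCCCCCCCCCCCCC)CC(O[Si](C)(C)C)=CC1(OC)O[Si](C)(C)C
F4 | step 7 | rac-allyl 2-[2-(triisopropylsilyloxy)heptadecyl]-4,6-bis(trimethylsilyloxy)benzoate | CCCCCCCCCCCCCCCC(O[Si](C(C)C)(C(C)C)C(C)C)Cc1cc(O[Si](C)(C)C)cc(O[Si](C)(C)C)c1C(=O)OCC=C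
F5 | step 7 | rac-allyl 2,4-dihydroxy-6-[2-(triisopropylsilyloxy)heptadecyl]benzoate | CCCCCCCCCCCCCCCC(O[Si](C(C)C)(C(C)C)C(C)C)Cc1cc(O)cc(O)c1C(=O)OCC=C
F6 | step 8 | rac-5-[2-(triisopropylsilyloxy)heptadecyl]-1,3-phenylene diacetate | CCCCCCCCCCCCCCCC(O[Si](C(C)C)(C(C)C)C(C)C)Cc1cc(OC(C)=O)cc(OC(C)=O)c1
F7 | step 8 | rac-5-(2-hydroxyheptadecyl)-1,3-phenylene diacetate | CCCCCCCCCCCCCCCC(O)Cc1cc(OC(C)=O)cc(OC(C)=O)c1
F8 | step 8 | 5-(2-oxoheptadecyl)-1,3-phenylene diacetate | CCCCCCCCCCCCCCCC(=O)Cc1cc(OC(C)=O)cc(OC(C)=O)c1
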